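**Retrosynthetic overview**
1. Feature used: in the dihydrofuran ring of 17, C3 (benzylic, O-acylated) and C2 (bonded to O1 and to the 2-propenyl carbon) are adjacent and cis. They map onto the carbanion carbon and the γ-carbon of a benzyl allyl ether whose γ-carbon is already held on the arene through O1.
2. Endgame: the enal goes back to an isopropenyl methyl group (allylic oxidation), and the two esters go back to the C3 alcohol and a silyl-protected side-chain carbinol (11).
3. Key disconnection: C2–C3 by a retro-[2,3]-Wittig shift, which expands the dihydrofuran to the eight-membered (Z)-3-methyl-4H,6H-1,5-benzodioxocine 9.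
4. 9 comes from the 3-methylidene ring 8 by alkene migration, 8 from salicyl alcohol 5 and dichloride 6 by two Williamson etherifications, and 5 from methyl 5-acetylsalicylate 1 (asymmetric transfer hydrogenation sets the side-chain centre).
5. Ring order: arene (purchased), then the eight-membered dioxocine (step 5), then the dihydrofuran by ring contraction (step 7).

Key step: step 7

Assumption (configuration): the target SMILES is read as (2R,3R) in the ring, which places the C2 alkenyl and C3 acyloxy groups cis, and (S) in the side chain.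
Assumption (ligand): the sense of induction of the chiral lithium base on this ring system cannot be derived from acyclic cases; the (S,S)-ligand is written, and its (R,R)-antipode is used without other change if a first run gives the (2S,3S) series.

**Route**

Step 1
Reactants: 1 methyl 5-acetyl-2-hydroxybenzoate
Product: 2 methyl 2-hydroxy-5-[(1S)-1-hydroxyethyl]benzoate
Conditions: RuCl(p-cymene)[(S,S)-TsDPEN] (1 mol%), HCO2H/Et3N (5:2), DMF, 40 °C
Reagents that add atoms: none
Why: Noyori asymmetric transfer hydrogenation; the (S,S)-catalyst should deliver hydride to the Re face of the aryl methyl ketone, as with acetophenone, to give the (S)-carbinol, while the ester and the hydrogen-bonded phenol stay untouched in the acidic medium.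

Step 2
Reactants: 2 methyl 2-hydroxy-5-[(1S)-1-hydroxyethyl]benzoate
Product: 4 methyl 5-[(1S)-1-(tert-butyldimethylsilyloxy)ethyl]-2-hydroxybenzoate, via bis-silyl ether 3 (not isolated)
Conditions: TBSCl (2.5 equiv), imidazole, DMF, rt; then MeOH, K2CO3 (0.2 equiv), 0 °C to rt
Reagents that add atoms: tert-butyldimethylsilyl chloride, CC(C)(C)[Si](C)(C)Cl
Why: Silylation of both hydroxyls followed by chemoselective methanolysis of the aryl silyl ether, whose phenoxide (ortho to the ester) is a far better leaving group than the secondary alkoxide, should leave only the side-chain silyl ether; the stereocentre is not touched.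

Step 3
Reactants: 4 methyl 5-[(1S)-1-(tert-butyldimethylsilyloxy)ethyl]-2-hydroxybenzoate
Product: 5 4-[(1S)-1-(tert-butyldimethylsilyloxy)ethyl]-2-(hydroxymethyl)phenol
Conditions: LiAlH4 (2.5 equiv), THF, 0 °C; aq. KNaC4H4O6 work-up
Reagents that add atoms: none
Why: Hydride reduction of the methyl ester to the benzylic alcohol; the phenol is carried as its aluminate and the secondary silyl ether is inert at 0 °C.

Step 4
Reactants: 5 4-[(1S)-1-(tert-butyldimethylsilyloxy)ethyl]-2-(hydroxymethyl)phenol; 6 3-chloro-2-(chloromethyl)prop-1-ene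
Product: 7 {5-[(1S)-1-(tert-butyldimethylsilyloxy)ethyl]-2-{[2-(chloromethyl)prop-2-en-1-yl]oxy}phenyl}methanol
Conditions: K2CO3, 6 (5 equiv), acetone, 55 °C
Reagents that add atoms: none
Why: Williamson etherification; K2CO3 deprotonates only the phenol, and the excess of the symmetrical allylic dichloride should hold the reaction at mono-substitution (direct and allylic displacement give the same product), keeping the second chloride for ring closure.

Step 5
Reactants: 7 {5-[(1S)-1-(tert-butyldimethylsilyloxy)ethyl]-2-{[2-(chloromethyl)prop-2-en-1-yl]oxy}phenyl}methanol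
Product: 8 8-[(1S)-1-(tert-butyldimethylsilyloxy)ethyl]-3-methylidene-3,4-dihydro-2H,6H-1,5-benzodioxocine
Conditions: NaH, n-Bu4NI (10 mol%), THF, slow addition to 0.005 M, 0 to 45 °C
Reagents that add atoms: none
Why: Intramolecular Williamson etherification (8-exo-tet) of the benzylic alkoxide on the allylic halide (iodide by Finkelstein exchange in the flask); high dilution disfavours oligomers, and the two arene carbons and the sp2 ring carbon lower the transannular strain of the eight-membered ring.

Step 6
Reactants: 8 8-[(1S)-1-(tert-butyldimethylsilyloxy)ethyl]-3-methylidene-3,4-dihydro-2H,6H-1,5-benzodioxocine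
Product: 9 (2Z)-8-[(1S)-1-(tert-butyldimethylsilyloxy)ethyl]-3-methyl-4H,6H-1,5-benzodioxocine
Conditions: t-BuOK (0.3 equiv), DMSO, rt
Reagents that add atoms: none
Why: Base-mediated prototropic isomerisation of an allyl aryl ether to the propenyl ether; the C2 hydrogens next to the aryloxy oxygen are the most acidic allylic hydrogens, the oxyallyl anion is reprotonated at the exocyclic CH2, and the ring allows only the Z enol ether, which as a conjugated trisubstituted alkene is also favoured thermodynamically.

Step 7
Reactants: 9 (2Z)-8-[(1S)-1-(tert-butyldimethylsilyloxy)ethyl]-3-methyl-4H,6H-1,5-benzodioxocine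
Product: 11 (2R,3R)-5-[(1S)-1-(tert-butyldimethylsilyloxy)ethyl]-2-(prop-1-en-2-yl)-2,3-dihydro-1-benzofuran-3-ol, via 6-lithiobenzodioxocine 10 (not isolated)
Conditions: t-BuLi (1.5 equiv), (S,S)-2,2'-(pentane-3,3-diyl)bis(4-isopropyl-4,5-dihydro-1,3-oxazole) (1.6 equiv), hexane/Et2O, −78 °C; then sat. aq NH4Cl
Reagents that add atoms: none
Why: Proposed new method: the t-BuLi·bis(oxazoline) complex removes one C6 hydrogen (benzylic, α to O5, with O1 placed to chelate lithium) to give the α-oxybenzyllithium 10, whose carbanion carbon bonds to the enol ether carbon C2 through a five-membered envelope transition state while the allylic C4–O5 bond breaks, which forms the C2–C3 bond of 11, contracts the eight-membered ring by three atoms and releases the C3 alkoxide and the isopropenyl group. The closest known reactions are [2,3]-Wittig ring contractions of large-ring allylic ethers and enantioselective [2,3]-Wittig rearrangements of acyclic benzyl allyl ethers under t-BuLi/bis(oxazoline) control; a medium ring whose γ-carbon is an aryl enol ether carbon is without precedent. The dihydrofuran ring closes transannularly in a 5-exo-trig sense, the C2=C3 π bond of 9 lying outside the new ring. Because C6 and C2 are already bridged by O1 and two arene carbons, the transition state is a cis-fused bicyclo[3.3.0] array and the ring fixes the Z enol ether, so the C3 oxygen and the C2 isopropenyl group should emerge cis (relative configuration from the ring), whereas the absolute configuration of both centres must come from the chiral lithium–ligand complex, since the remote silyloxyethyl centre exerts no facial bias. The step needs lithiation at C6 in preference to the vinylic C2–H, the allylic C4–H2, the arene and the side-chain methine, and [2,3] in preference to [1,2] migration. The unhindered benzylic OCH2 is the kinetically most acidic site, the side-chain C–H is tertiary and shielded by the silyl group, and −78 °C favours the concerted shift over the radical-pair [1,2] path.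

Step 8
Reactants: 11 (2R,3R)-5-[(1S)-1-(tert-butyldimethylsilyloxy)ethyl]-2-(prop-1-en-2-yl)-2,3-dihydro-1-benzofuran-3-ol; 12 3-methylbutanoyl chloride
Product: 13 (2R,3R)-5-[(1S)-1-(tert-butyldimethylsilyloxy)ethyl]-2-(prop-1-en-2-yl)-2,3-dihydro-1-benzofuran-3-yl 3-methylbutanoate
Conditions: 12 (1.3 equiv), pyridine, DMAP (10 mol%), CH2Cl2, 0 °C
Reagents that add atoms: none
Why: DMAP-catalysed acylation of the secondary benzylic alcohol by the acid chloride; only the O–H bond is broken, so C3 keeps its configuration, and the mild base at 0 °C should avoid elimination to the benzofuran.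

Step 9
Reactants: 13 (2R,3R)-5-[(1S)-1-(tert-butyldimethylsilyloxy)ethyl]-2-(prop-1-en-2-yl)-2,3-dihydro-1-benzofuran-3-yl 3-methylbutanoate
Product: 14 (2R,3R)-5-[(1S)-1-hydroxyethyl]-2-(prop-1-en-2-yl)-2,3-dihydro-1-benzofuran-3-yl 3-methylbutanoate
Conditions: n-Bu4NF, AcOH (1:1), THF, 0 °C to rt
Reagents that add atoms: none
Why: Fluoride-induced Si–O cleavage driven by the Si–F bond; buffering with acetic acid keeps the medium non-basic so that the C3 ester is neither cleaved nor shifted, and no acid strong enough to ionise the p-alkoxybenzylic carbinol is present.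

Step 10
Reactants: 14 (2R,3R)-5-[(1S)-1-hydroxyethyl]-2-(prop-1-en-2-yl)-2,3-dihydro-1-benzofuran-3-yl 3-methylbutanoate
Product: 15 (2R,3R)-5-[(1S)-1-(acetyloxy)ethyl]-2-(prop-1-en-2-yl)-2,3-dihydro-1-benzofuran-3-yl 3-methylbutanoate
Conditions: Ac2O, pyridine, DMAP (5 mol%), CH2Cl2, 0 °C
Reagents that add atoms: acetic anhydride, CC(=O)OC(C)=O
Why: DMAP-catalysed acetylation of the secondary alcohol with retention, since only the O–H bond reacts.

Step 11
Reactants: 15 (2R,3R)-5-[(1S)-1-(acetyloxy)ethyl]-2-(prop-1-en-2-yl)-2,3-dihydro-1-benzofuran-3-yl 3-methylbutanoate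
Product: 17 (2R,3R)-5-[(1S)-1-(acetyloxy)ethyl]-2-(3-oxoprop-1-en-2-yl)-2,3-dihydro-1-benzofuran-3-yl 3-methylbutanoate, via allylic alcohol 16 (not isolated)
Conditions: SeO2 (1.5 equiv), 1,4-dioxane, 70 °C
Reagents that add atoms: selenium dioxide, O=[Se]=O
Why: Riley allylic oxidation; the ene reaction of SeO2 at the terminal CH2 of the 1,1-disubstituted alkene takes hydrogen from the methyl group (preferred over the oxygen-bearing methine C2–H), a [2,3]-sigmatropic shift of the allylseleninic acid gives the allylic alcohol 16, and this is oxidised on in the same flask to the conjugated aldehyde without touching a stereocentre.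

**Compound list**
1 | methyl 5-acetyl-2-hydroxybenzoate | CC(=O)c1ccc(O)c(C(=O)OC)c1 | starting material
2 | methyl 2-hydroxy-5-[(1S)-1-hydroxyethyl]benzoate | COC(=O)c1cc([C@H](C)O)ccc1O | intermediate
3 | methyl 2-(tert-butyldimethylsilyloxy)-5-[(1S)-1-(tert-butyldimethylsilyloxy)ethyl]benzoate (not isolated) | COC(=O)c1cc([C@H](C)O[Si](C)(C)C(C)(C)C)ccc1O[Si](C)(C)C(C)(C)C | intermediate
4 | methyl 5-[(1S)-1-(tert-butyldimethylsilyloxy)ethyl]-2-hydroxybenzoate | COC(=O)c1cc([C@H](C)O[Si](C)(C)C(C)(C)C)ccc1O | intermediate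
5 | 4-[(1S)-1-(tert-butyldimethylsilyloxy)ethyl]-2-(hydroxymethyl)phenol | OCc1cc([C@H](C)O[Si](C)(C)C(C)(C)C)ccc1O | intermediate
6 | 3-chloro-2-(chloromethyl)prop-1-ene | C=C(CCl)CCl | starting material
7 | {5-[(1S)-1-(tert-butyldimethylsilyloxy)ethyl]-2-{[2-(chloromethyl)prop-2-en-1-yl]oxy}phenyl}methanol | C=C(CCl)COc1ccc([C@H](C)O[Si](C)(C)C(C)(C)C)cc1CO | intermediate
8 | 8-[(1S)-1-(tert-butyldimethylsilyloxy)ethyl]-3-methylidene-3,4-dihydro-2H,6H-1,5-benzodioxocine | C=C1COCc2cc([C@H](C)O[Si](C)(C)C(C)(C)C)ccc2OC1 | intermediate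
9 | (2Z)-8-[(1S)-1-(tert-butyldimethylsilyloxy)ethyl]-3-methyl-4H,6H-1,5-benzodioxocine | C/C1=C/Oc2ccc([C@H](C)O[Si](C)(C)C(C)(C)C)cc2COC1 | intermediate
10 | 6-lithio derivative of 9, held as its bis(oxazoline) complex; configuration at C6 labile and not assigned (not isolated) | C/C1=C/Oc2ccc([C@H](C)O[Si](C)(C)C(C)(C)C)cc2C([Li])OC1 | intermediate
11 | (2R,3R)-5-[(1S)-1-(tert-butyldimethylsilyloxy)ethyl]-2-(prop-1-en-2-yl)-2,3-dihydro-1-benzofuran-3-ol (cis) | C=C(C)[C@H]1Oc2ccc([C@H](C)O[Si](C)(C)C(C)(C)C)cc2[C@H]1O | intermediate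
12 | 3-methylbutanoyl chloride | CC(C)CC(Cl)=O | starting material
13 | (2R,3R)-5-[(1S)-1-(tert-butyldimethylsilyloxy)ethyl]-2-(prop-1-en-2-yl)-2,3-dihydro-1-benzofuran-3-yl 3-methylbutanoate | C=C(C)[C@H]1Oc2ccc([C@H](C)O[Si](C)(C)C(C)(C)C)cc2[C@H]1OC(=O)CC(C)C | intermediate
14 | (2R,3R)-5-[(1S)-1-hydroxyethyl]-2-(prop-1-en-2-yl)-2,3-dihydro-1-benzofuran-3-yl 3-methylbutanoate | C=C(C)[C@H]1Oc2ccc([C@H](C)O)cc2[C@H]1OC(=O)CC(C)C | intermediate
15 | (2R,3R)-5-[(1S)-1-(acetyloxy)ethyl]-2-(prop-1-en-2-yl)-2,3-dihydro-1-benzofuran-3-yl 3-methylbutanoate | C=C(C)[C@H]1Oc2ccc([C@H](C)OC(C)=O)cc2[C@H]1OC(=O)CC(C)C | intermediate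
16 | (2R,3R)-5-[(1S)-1-(acetyloxy)ethyl]-2-(3-hydroxyprop-1-en-2-yl)-2,3-dihydro-1-benzofuran-3-yl 3-methylbutanoate (not isolated) | C=C(CO)[C@H]1Oc2ccc([C@H](C)OC(C)=O)cc2[C@H]1OC(=O)CC(C)C | intermediate
17 | (2R,3R)-5-[(1S)-1-(acetyloxy)ethyl]-2-(3-oxoprop-1-en-2-yl)-2,3-dihydro-1-benzofuran-3-yl 3-methylbutanoate (CNP0252902.1) | C=C(C=O)[C@H]1Oc2ccc([C@H](C)OC(C)=O)cc2[C@H]1OC(=O)CC(C)C | target

**Totals**
Total step count: 11. Longest linear sequence: 11 steps (1 to 17); 6 and 12 are purchased and enter in steps 4 and 8.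

**Steps most likely to fail**

1. Step 7. Possible failures as processes:
   - lithiation at the wrong site (vinylic C2–H, allylic C4–H2, or the side-chain methine followed by silyl migration to carbon);
   - collapse of the benzyllithium by a [1,2]-shift to a seven-membered benzoxepinol;
   - weak facial discrimination by the ligand, which would give the separable (2S,3S) diastereomer;
   - a ring conformation that does not reach the envelope geometry.

   Fallback (known chemistry), setting out from 5 and returning at 13, so that steps 4 to 8 are bypassed. MnO2 (CH2Cl2, rt) should oxidise the benzylic alcohol to 5-[(1S)-1-(tert-butyldimethylsilyloxy)ethyl]-2-hydroxybenzaldehyde F1. Horner–Wadsworth–Emmons olefination with diethyl (2-methylprop-2-en-1-yl)phosphonate (NaH, 2.2 equiv, THF) should give 2-[(1E)-3-methylbuta-1,3-dien-1-yl]-4-[(1S)-1-(tert-butyldimethylsilyloxy)ethyl]phenol F2. Pivaloyl chloride/Et3N then masks the phenol as 2-[(1E)-3-methylbuta-1,3-dien-1-yl]-4-[(1S)-1-(tert-butyldimethylsilyloxy)ethyl]phenyl 2,2-dimethylpropanoate F3. Shi epoxidation with the L-fructose-derived ketone (KHSO5 as 2KHSO5·KHSO4·K2SO4, K2CO3 buffer, MeCN/dimethoxymethane, 0 °C) is expected to epoxidise only the trans-disubstituted styrenyl alkene and give 2-[(2S,3S)-3-(prop-1-en-2-yl)oxiran-2-yl]-4-[(1S)-1-(tert-butyldimethylsilyloxy)ethyl]phenyl 2,2-dimethylpropanoate F4. K2CO3/MeOH removes the pivalate, and the phenoxide should open the vinyl epoxide at the allylic carbon with inversion to give trans (2R,3S)-5-[(1S)-1-(tert-butyldimethylsilyloxy)ethyl]-2-(prop-1-en-2-yl)-2,3-dihydro-1-benzofuran-3-ol F5. Mitsunobu esterification with 3-methylbutanoic acid (PPh3, diisopropyl azodicarboxylate, THF, 0 °C) inverts C3 and gives the cis ester 13 directly.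

2. Step 6. Possible failures as processes: migration of the alkene toward the benzyl ether oxygen (an alkyl enol ether that cannot rearrange), incomplete migration, or base-induced loss of the silyl ether.

   Fallback, setting out from 4 and returning at 9, with the position of the double bond fixed by construction. Cu(OAc)2-promoted O-vinylation of the phenol with 2,4,6-trivinylcyclotriboroxane–pyridine complex (pyridine, CH2Cl2, air, rt) should give methyl 2-(ethenyloxy)-5-[(1S)-1-(tert-butyldimethylsilyloxy)ethyl]benzoate F6. LiAlH4 (THF, 0 °C) reduces the ester to [2-(ethenyloxy)-5-[(1S)-1-(tert-butyldimethylsilyloxy)ethyl]phenyl]methanol F7. NaH/3-chloro-2-methylprop-1-ene (THF/DMF) gives tert-butyl[(1S)-1-{4-(ethenyloxy)-3-[(2-methylprop-2-en-1-yloxy)methyl]phenyl}ethoxy]dimethylsilane F8. Ring-closing metathesis of the aryl vinyl ether with the 1,1-disubstituted alkene (second-generation Hoveyda–Grubbs catalyst, toluene, 80 °C, high dilution) should close the eight-membered ring as the trisubstituted aryl enol ether 9, with Z enforced by the ring.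

3. Step 11. Possible failures as processes: heat- and acid-promoted ionisation of the two benzylic esters (loss of 3-methylbutanoic acid across C2–C3 toward the benzofuran, racemisation of the p-alkoxybenzylic acetate), hydrogen abstraction at C2–H instead of the methyl group, or over-oxidation.

   Fallback, setting out from 15 and returning at 17. The four-electron oxidation is split into two mild operations. Catalytic SeO2 (0.3 equiv) with anhydrous t-BuOOH in CH2Cl2 at rt should stop at the allylic alcohol 16, which is isolated. Dess–Martin periodinane buffered with NaHCO3 (CH2Cl2, 0 °C) then gives 17 (new compound: none F0).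

**Further compounds**
F1 | step 7 | 5-[(1S)-1-(tert-butyldimethylsilyloxy)ethyl]-2-hydroxybenzaldehyde | O=Cc1cc([C@H](C)O[Si](C)(C)C(C)(C)C)ccc1O
F2 | step 7 | 2-[(1E)-3-methylbuta-1,3-dien-1-yl]-4-[(1S)-1-(tert-butyldimethylsilyloxy)ethyl]phenol | C=C(C)/C=C/c1cc([C@H](C)O[Si](C)(C)C(C)(C)C)ccc1O
F3 | step 7 | 2-[(1E)-3-methylbuta-1,3-dien-1-yl]-4-[(1S)-1-(tert-butyldimethylsilyloxy)ethyl]phenyl 2,2-dimethylpropanoate | C=C(C)/C=C/c1cc([C@H](C)O[Si](C)(C)C(C)(C)C)ccc1OC(=O)C(C)(C)C
F4 | step 7 | 2-[(2S,3S)-3-(prop-1-en-2-yl)oxiran-2-yl]-4-[(1S)-1-(tert-butyldimethylsilyloxy)ethyl]phenyl 2,2-dimethylpropanoate | C=C(C)[C@@H]1O[C@H]1c1cc([C@H](C)O[Si](C)(C)C(C)(C)C)ccc1OC(=O)C(C)(C)C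
F5 | step 7 | (2R,3S)-5-[(1S)-1-(tert-butyldimethylsilyloxy)ethyl]-2-(prop-1-en-2-yl)-2,3-dihydro-1-benzofuran-3-ol (trans) | C=C(C)[C@H]1Oc2ccc([C@H](C)O[Si](C)(C)C(C)(C)C)cc2[C@@H]1O
F6 | step 6 | methyl 2-(ethenyloxy)-5-[(1S)-1-(tert-butyldimethylsilyloxy)ethyl]benzoate | COC(=O)c1cc([C@H](C)O[Si](C)(C)C(C)(C)C)ccc1OC=C
F7 | step 6 | [2-(ethenyloxy)-5-[(1S)-1-(tert-butyldimethylsilyloxy)ethyl]phenyl]methanol | OCc1cc([C@H](C)O[Si](C)(C)C(C)(C)C)ccc1OC=C
F8 | step 6 | tert-butyl[(1S)-1-{4-(ethenyloxy)-3-[(2-methylprop-2-en-1-yloxy)methyl]phenyl}ethoxy]dimethylsilane | C=C(C)COCc1cc([C@H](C)O[Si](C)(C)C(C)(C)C)ccc1OC=C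
F0 | step 11 | none | none
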